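## The problem

Compound 17, (R)-3-hydroxy-5-[4-hydroxy-3-(3-methylbut-2-en-1-yl)benzyl]-4-(4-hydroxyphenyl)furan-2(5H)-one, is a monocyclic 3-hydroxybutenolide, the enol form of an α-keto γ-lactone. Three adjacent ring carbons must each be dressed differently: C3 with oxygen, C4 directly with ring A (4-hydroxyphenyl), and C5, through the C6 methylene, with ring B (4-hydroxy-3-prenylphenyl). C5 (R) is the only stereocentre, so no other centre can set or repair it; it must come from a reagent- or catalyst-controlled event and then be carried untouched. It is the γ-carbon of a butenolide, allylic and α to the ring oxygen, so once the enol oxygen is capped its hydrogen is open to amine bases stronger than pyridine, and opening of the lactone under base would expose a retro-aldol between C4 and C5. The prenyl group rules out strong protic or Lewis acids, hydrogenation and free electrophilic halogen late in the route, and the free enol is attacked at C4 by electrophiles and oxidants. Rings A and B differ only in the prenyl group, so a route that adds it late must tell two para-oxygenated phenyl rings apart. The enabling feature is that C5 carries two arylmethyl-type arms, C4 with ring A and C6 with ring B: without the prenyl group the aryl groups are identical, C5 is the prochiral carbinol carbon of a symmetrical 1,3-diarylpropan-2-ol, and C4 and C6 are enantiotopic benzylic methylenes. An acetate unit on the carbinol oxygen (the future O1–C2 bond) can then supply C2 and C3, and C3–C4 can be made by carbene insertion into a benzylic C–H bond of one arm; the choice of arm fixes C5, and the configuration created at C4 is irrelevant because C4 ends trigonal.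

## Retrosynthesis

**17 to 16 (three O–C bonds).** The last step should only unmask oxygen. Cutting the two aryl O–CH2 bonds and the enol O–acyl bond leads to 16, the bis(methoxymethyl) ether enol acetate. Acetal and ester masks are preferred to methyl or benzyl ethers, whose removal by boron halides or hydrogenolysis the prenyl group would not survive, and all three fall in one acidic methanolysis. The skeleton is not simplified; the forward step must be mild enough to spare the prenyl alkene and C5.

**16 to 14 and 15 (ring B C–CH2 bond).** Cutting the bond between ring B and the prenyl CH2 gives aryl bromide 14 and prenylstannane 15, to be joined by Stille coupling. Direct C-prenylation of a phenol, or Claisen rearrangement of a reverse-prenyl ether, would need ring B as a free phenol beside a masked ring A, a selective O-protection that two similar phenols do not offer. The coupling is neutral and must deliver the linear prenyl isomer.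

**14 to 13 (ring B C–Br bond).** Here rings A and B are told apart, by electronics and not by protecting groups. In 13 ring A is conjugated with the acetoxy-substituted enoate and is deactivated at the positions ortho to its ether oxygen, while ring B is an ordinary para-alkyl aryl ether; the acetate also lowers the nucleophilicity of C4. Differentiation by phenol acidity was set aside: once the enol is deprotonated the butenolide no longer withdraws from ring A and the acidity gap closes. The bromination must find ring B, stop at one bromine and leave the enol acetate alone.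

**13 to 11 (C3 and C4 back to sp3; enol O–acyl bond).** Removing the acetyl group and returning C3 to a carbinol and C4 to a methine gives hydroxy lactone 11; enol 12 lies between and need not be isolated. Oxidation of 11 gives a 2,3-dioxo lactone that can enolise only towards C4, so the conjugated enol forms by itself and the configurations at C3 and C4 cease to matter. The forward sequence must not over-oxidise the enol and must acetylate with a base too weak to touch the C5 hydrogen.

**11 to 10 (C3–O bond).** Cutting C3–O leads to lactone 10 and calls for enolate hydroxylation. Carrying the C3 oxygen through the ring-forming step would need a substituted diazo ester, a different carbene class from the acceptor-only diazoacetates for which chiral carboxamidate catalysts work best. Adding the oxygen afterwards costs one step; either C3 epimer serves.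

**10 to 9 (C3–C4 bond, lactone ring).** This is the strategic cut. Breaking C3–C4 opens the lactone to diazoacetate 9 of a symmetrical carbinol, an achiral compound with no ring and no stereocentre. The neighbouring cuts reward less: C4–C5 in the aldol sense would need an absolute-stereocontrolled aldol addition to an enolisable aldehyde, and C2–O1 alone would leave both stereocentres in an open chain. Forward, a chiral dirhodium carboxamidate, Rh2(4R-MPPIM)4, must turn 9 into a carbene that inserts into a benzylic C–H bond of one enantiotopic arm only, in preference to the arenes, and 10 must be freed of any diastereomer carrying the opposite C5.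

**9 to 6 and 7 (C=N2 and ester C–O bonds).** The diazo group is traced to bromide 8, and the ester to carbinol 6 and bromoacetyl bromide 7. This two-step diazoacetate synthesis runs cold and near neutrality and keeps the methoxymethyl ethers.

**6 to 2 and 3, and 2 to 1 (two ring–CH2 bonds; the C–Mg bond).** Carbinol 6 is cut at both aryl–CH2 bonds, giving two equivalents of aryl Grignard reagent 2 and the three-carbon electrophile epichlorohydrin 3, with chlorohydrin 4 and epoxide 5 as the stages between. Reagent 2 is made once, by magnesium insertion into the catalogue bromide 1, and kept as a titrated THF solution that serves both openings. An aryl Grignard reagent is preferred to a benzylic one, which would need a non-stock benzylic chloride and is prone to homocoupling. The two copper-catalysed epoxide openings need only be regioselective for the CH2 terminus; 5 may be racemic because 6 is achiral.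

## Roads not taken

**Alternative 1:** The cut removes C2 and C3 as two carbonyl units and breaks C3–C4, C2–C3 and O1–C2, leading to trans-epoxide A2, in which ring B already carries bromine as a placeholder for prenyl. Forward, the tetracarbonylcobaltate anion, [Co(CO)4]−, would open A2 at the benzylic carbon, two successive carbonylations would give an α-keto acyl cobalt species, and the C5 alkoxide would close on it to give 3-hydroxybutenolide A1 in one operation.
- Merits: the whole oxidised lactone forms at once, C5 comes from a well-understood asymmetric epoxidation, and the rings are differentiated from the start, so only cross-coupling and unmasking would remain after A1.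
- Weak points: after the first carbonylation the acyl cobalt alkoxide is the intermediate that collapses to a β-lactone in epoxide carbonylation, and the second carbonylation would have to outrun that fast ring closure. Double carbonylation is established for benzylic halides, not for epoxides, so the step would have to be invented. A2 is also a para-alkoxyphenyl epoxide, the kind that isomerises to a ketone under the Lewis acidic conditions such catalysts need.
- Comparison: this road is shorter by several steps and avoids the late ring discrimination of step 9. The adopted plan sets against it a key step of an established reaction class and an achiral precursor made in five simple steps.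

**Alternative 2:** The cut breaks the C4–ring A bond, C2–C3 and O1–C2, leading to propargylic alcohol A4 (an ynol ether with ring B fully prenylated), aryl Grignard reagent A5 and a carboxylating agent. Forward, the magnesium alkoxide of A4 would direct anti addition of A5 across the triple bond (aryl to C4, magnesium to C3), and carboxylation and closure on the C5 oxygen would give protected target A3.
- Merits: a convergent three-component assembly with the prenyl group present from the beginning, C5 from asymmetric alkynylation or ynone reduction, and few steps.
- Weak points: alkoxide-directed anti-carbomagnesiation is known for alkyl- and aryl-substituted propargylic alcohols, but an ynol ether is polarised so that nucleophiles prefer the oxygen-bearing carbon, C3, the opposite of what is required. Enantiopure A4 needs an enolisable, self-condensing arylacetaldehyde or the matching ynone. Removing the 4-methoxybenzyl group from the enol oxygen of A3 needs oxidative or acidic conditions that threaten the electron-rich prenylated ring.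
- Comparison: this road is shorter and needs no ring discrimination. The adopted plan is longer but each step has direct precedent and its unmasking is compatible with the prenyl group.

**Alternative 3:** The cut breaks O1–C5 and O1–C2 (oxygen insertion), leading to racemic cyclobutanone A7. Forward, a Baeyer–Villiger monooxygenase would insert oxygen between the carbonyl carbon and the substituted α-carbon of one enantiomer of A7 while the other racemises by enolisation, giving lactone A6 with C5 arranged as in the target.
- Merits: mild aqueous conditions that spare the prenyl group, possible full conversion to one enantiomer, and ring B complete from the start.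
- Weak points: the key step forms no C–C bond and gives only a 5-monosubstituted lactone. Ring A and the C3 oxygen would still need dehydrogenation to a butenolide, conjugate arylation, hydroxylation and oxidation, passing through a 5-substituted butenolide with a labile γ-hydrogen. Enzymatic oxidation of 2-substituted cyclobutanones often gives both regioisomeric lactones, racemisation at enzyme-compatible pH is slow, and acceptance of so bulky a substrate would need screening.
- Comparison: this road is gentler on the prenyl group and needs no ring discrimination. The adopted plan makes a skeletal bond, the ring and the stereocentre in one step with a known catalyst class and needs fewer steps after the key step.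

Key step: step 6

Assumption: Rh2(4R-MPPIM)4 is taken to fix C4 in the sense known for benzylic insertion of 2-arylethyl diazoacetates and to favour the 4,5-cis lactone as with other symmetrical secondary diazoacetates; if the first run shows 5S material, Rh2(4S-MPPIM)4 replaces it and nothing else changes.

## Route

Step 1
Reactants: 1 1-bromo-4-(methoxymethoxy)benzene
Product: 2 4-(methoxymethoxy)phenylmagnesium bromide (titrated THF solution, kept under argon)
Conditions: Mg turnings (1.1 equiv), THF, 40 °C
Reagents that add atoms: magnesium, [Mg]
Why: Grignard reagent formation by insertion of magnesium into the aryl C–Br bond; the methoxymethyl ether is inert to the organomagnesium, and one titrated solution supplies both epoxide openings that follow.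

Step 2
Reactants: 2 4-(methoxymethoxy)phenylmagnesium bromide; 3 (±)-epichlorohydrin
Product: 5 (±)-2-[4-(methoxymethoxy)benzyl]oxirane, via (±)-1-chloro-3-[4-(methoxymethoxy)phenyl]propan-2-ol 4 (not isolated)
Conditions: 2 (1.0 equiv), CuI (5 mol %), 3 (1.1 equiv), THF, −40 → 0 °C; then aq NaOH (2 M), rt
Reagents that add atoms: none
Why: Copper-catalysed Grignard opening of epichlorohydrin occurs at the unsubstituted epoxide carbon, and hydroxide then closes the chlorohydrin to the epoxide by intramolecular Williamson substitution; the methoxymethyl ether is inert to both.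

Step 3
Reactants: 5 (±)-2-[4-(methoxymethoxy)benzyl]oxirane; 2 4-(methoxymethoxy)phenylmagnesium bromide
Product: 6 1,3-bis[4-(methoxymethoxy)phenyl]propan-2-ol
Conditions: 2 (1.3 equiv), CuI (10 mol %), THF, −30 → 0 °C; H2O work-up
Reagents that add atoms: none
Why: Copper-catalysed SN2 opening of the monosubstituted epoxide at its CH2 terminus by Grignard reagent 2; the second aryl group makes the carbinol symmetrical and achiral, so the racemic nature of 5 is of no consequence.

Step 4
Reactants: 6 1,3-bis[4-(methoxymethoxy)phenyl]propan-2-ol; 7 bromoacetyl bromide
Product: 8 1,3-bis[4-(methoxymethoxy)phenyl]propan-2-yl bromoacetate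
Conditions: 7 (1.5 equiv), NaHCO3 (3 equiv), MeCN, 0 °C
Reagents that add atoms: none
Why: Acylation of the secondary alcohol by the acid bromide (first half of the Fukuyama diazoacetate synthesis); NaHCO3 takes up HBr, so the acid-labile methoxymethyl ethers are not exposed.

Step 5
Reactants: 8 1,3-bis[4-(methoxymethoxy)phenyl]propan-2-yl bromoacetate
Product: 9 1,3-bis[4-(methoxymethoxy)phenyl]propan-2-yl diazoacetate
Conditions: TsNHNHTs (2 equiv), DBU (5 equiv), THF, 0 °C
Reagents that add atoms: N,N'-bis(4-methylbenzenesulfonyl)hydrazine, Cc1ccc(cc1)S(=O)(=O)NNS(=O)(=O)c1ccc(C)cc1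
Why: N-Alkylation of the ditosylhydrazine by the bromoacetate followed by twofold base-induced loss of sulfinate gives the diazoacetate (Fukuyama method); the conditions are cold and basic and touch nothing else.

Step 6
Reactants: 9 1,3-bis[4-(methoxymethoxy)phenyl]propan-2-yl diazoacetate
Product: 10 (4S,5R)-5-[4-(methoxymethoxy)benzyl]-4-[4-(methoxymethoxy)phenyl]dihydrofuran-2(3H)-one (4,5-cis)
Conditions: Rh2(4R-MPPIM)4 (1 mol %; MPPIM = methyl 1-(3-phenylpropanoyl)-2-oxoimidazolidine-4-carboxylate), CH2Cl2, reflux, 9 added by syringe pump over 10 h; chromatographic removal of the trans lactone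
Reagents that add atoms: none
Why: Loss of N2 from 9 at an axial site of the catalyst (two divalent rhodium centres bridged by four chiral carboxamidates) gives an electrophilic rhodium carbene, which inserts into a benzylic C–H bond of one arm through a concerted, three-centre, hydride-transfer-like transition state, so C3–C4 forms with retention at C4 and the catalyst is released. The closest known reaction type is the chiral dirhodium carboxamidate-catalysed intramolecular C–H insertion of alkyl diazoacetates to γ-butyrolactones, shown for benzylic C–H bonds of 2-arylethyl diazoacetates and for arm-selective insertion in symmetrical secondary diazoacetates (3-pentyl, cyclohexyl, 1,3-dialkoxypropan-2-yl). The lactone ring closes by C–C bond formation between the carbene carbon and the carbon β to the ester oxygen (1,5-insertion through a five-membered transition state); the four-membered mode at the carbinol C–H and remote modes are disfavoured with carboxamidate ligands. C4 is set by which of the two diastereotopic benzylic hydrogens the ligand pocket presents to the carbene, and C5 by which enantiotopic arm reacts; with N-acylimidazolidinone ligands the spectator arm should point away from the ester groups of the catalyst, which places it cis to the C4 aryl group. Taking the C4 sense from 2-arylethyl diazoacetates, the 4R ligand series should give 4S and hence the cis lactone (4S,5R). Chemoselectivity against addition to the electron-rich arenes, carbene dimerisation and O–H insertion rests on the mild electrophilicity of carboxamidate carbenes, on activation of the benzylic C–H bond by the para oxygen, and on slow addition under dry conditions. Because a trans lactone formed with the same C4 sense would be 5S, the diastereomers are separated and the enantiomeric purity of 10 is checked before C4 is flattened.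

Step 7
Reactants: 10 (4S,5R)-5-[4-(methoxymethoxy)benzyl]-4-[4-(methoxymethoxy)phenyl]dihydrofuran-2(3H)-one
Product: 11 (3R,4R,5R)-3-hydroxy-5-[4-(methoxymethoxy)benzyl]-4-[4-(methoxymethoxy)phenyl]dihydrofuran-2(3H)-one
Conditions: NaN(SiMe3)2 (1.1 equiv), THF, −78 °C; 2-(phenylsulfonyl)-3-phenyloxaziridine (1.3 equiv), −78 °C; AcOH quench
Reagents that add atoms: 2-(phenylsulfonyl)-3-phenyloxaziridine, O=S(=O)(c1ccccc1)N1OC1c1ccccc1
Why: Sodium enolate hydroxylation with the Davis oxaziridine; oxygen should enter anti to the C4 aryl group, but the C3 configuration is lost in step 8, and the aryl acetals tolerate the amide base.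

Step 8
Reactants: 11 (3R,4R,5R)-3-hydroxy-5-[4-(methoxymethoxy)benzyl]-4-[4-(methoxymethoxy)phenyl]dihydrofuran-2(3H)-one
Product: 13 (R)-5-[4-(methoxymethoxy)benzyl]-4-[4-(methoxymethoxy)phenyl]-2-oxo-2,5-dihydrofuran-3-yl acetate, via (R)-3-hydroxy-5-[4-(methoxymethoxy)benzyl]-4-[4-(methoxymethoxy)phenyl]furan-2(5H)-one 12 (not isolated)
Conditions: Dess–Martin periodinane (1.3 equiv), CH2Cl2, 0 °C → rt; then pyridine (6 equiv), Ac2O (3 equiv), 0 °C → rt
Reagents that add atoms: acetic anhydride, CC(=O)OC(C)=O
Why: Dess–Martin oxidation gives the 2,3-dioxo lactone, which can enolise only towards C4 and settles as the conjugated enol 12, erasing C3 and C4 while C5 is untouched. Acetic anhydride with pyridine, a base too weak to remove the C5 hydrogen of the capped butenolide, then acetylates the acidic enol.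

Step 9
Reactants: 13 (R)-5-[4-(methoxymethoxy)benzyl]-4-[4-(methoxymethoxy)phenyl]-2-oxo-2,5-dihydrofuran-3-yl acetate
Product: 14 (R)-5-[3-bromo-4-(methoxymethoxy)benzyl]-4-[4-(methoxymethoxy)phenyl]-2-oxo-2,5-dihydrofuran-3-yl acetate
Conditions: NBS (1.05 equiv), MeCN, 0 °C → rt, dark
Reagents that add atoms: N-bromosuccinimide, O=C1CCC(=O)N1Br
Why: Electrophilic aromatic bromination with NBS in MeCN, a standard nuclear bromination of alkoxyarenes; ring B is a para-alkyl aryl ether, whereas ring A is deactivated at the positions ortho to its ether oxygen by the conjugated acetoxy enoate, and the tetrasubstituted, electron-poor enol acetate alkene should not compete. One equivalent and the deactivating effect of the first bromine should limit the reaction to mono-substitution ortho to the ether oxygen.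

Step 10
Reactants: 14 (R)-5-[3-bromo-4-(methoxymethoxy)benzyl]-4-[4-(methoxymethoxy)phenyl]-2-oxo-2,5-dihydrofuran-3-yl acetate; 15 tributyl(3-methylbut-2-en-1-yl)stannane
Product: 16 (R)-5-[4-(methoxymethoxy)-3-(3-methylbut-2-en-1-yl)benzyl]-4-[4-(methoxymethoxy)phenyl]-2-oxo-2,5-dihydrofuran-3-yl acetate
Conditions: 15 (1.5 equiv), Pd(PPh3)4 (5 mol %), DMF, 100 °C
Reagents that add atoms: none
Why: Stille coupling: oxidative addition of zerovalent palladium into the aryl–Br bond, transmetalation from the allylic stannane and reductive elimination at the less hindered allyl terminus should give the linear prenyl arene. The conditions are neutral, so the enol acetate, the acetals and C5 are not at risk.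

Step 11
Reactants: 16 (R)-5-[4-(methoxymethoxy)-3-(3-methylbut-2-en-1-yl)benzyl]-4-[4-(methoxymethoxy)phenyl]-2-oxo-2,5-dihydrofuran-3-yl acetate
Product: 17 (R)-3-hydroxy-5-[4-hydroxy-3-(3-methylbut-2-en-1-yl)benzyl]-4-(4-hydroxyphenyl)furan-2(5H)-one
Conditions: HCl (3 M aq)/MeOH 1:5, rt → 40 °C
Reagents that add atoms: none
Why: Acid-catalysed methanolysis cleaves both methoxymethyl acetals (as dimethoxymethane) and transesterifies the enol acetate; dilute methanolic HCl near room temperature is the usual way to unmask ortho-prenylphenols, and C5 has no acid-mediated epimerisation path.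

## Compound list

1 | 1-bromo-4-(methoxymethoxy)benzene | COCOc1ccc(Br)cc1 | starting material
2 | 4-(methoxymethoxy)phenylmagnesium bromide | COCOc1ccc([Mg]Br)cc1 | intermediate
3 | (±)-epichlorohydrin, 2-(chloromethyl)oxirane | ClCC1CO1 | starting material
4 | (±)-1-chloro-3-[4-(methoxymethoxy)phenyl]propan-2-ol | COCOc1ccc(CC(O)CCl)cc1 | intermediate (not isolated)
5 | (±)-2-[4-(methoxymethoxy)benzyl]oxirane | COCOc1ccc(CC2CO2)cc1 | intermediate
6 | 1,3-bis[4-(methoxymethoxy)phenyl]propan-2-ol | COCOc1ccc(CC(O)Cc2ccc(OCOC)cc2)cc1 | intermediate
7 | bromoacetyl bromide | BrCC(Br)=O | starting material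
8 | 1,3-bis[4-(methoxymethoxy)phenyl]propan-2-yl bromoacetate | COCOc1ccc(CC(Cc2ccc(OCOC)cc2)OC(=O)CBr)cc1 | intermediate
9 | 1,3-bis[4-(methoxymethoxy)phenyl]propan-2-yl diazoacetate | COCOc1ccc(CC(Cc2ccc(OCOC)cc2)OC(=O)C=[N+]=[N-])cc1 | intermediate
10 | (4S,5R)-5-[4-(methoxymethoxy)benzyl]-4-[4-(methoxymethoxy)phenyl]dihydrofuran-2(3H)-one (4,5-cis) | COCOc1ccc(C[C@H]2OC(=O)C[C@H]2c2ccc(OCOC)cc2)cc1 | intermediate
11 | (3R,4R,5R)-3-hydroxy-5-[4-(methoxymethoxy)benzyl]-4-[4-(methoxymethoxy)phenyl]dihydrofuran-2(3H)-one | COCOc1ccc(C[C@H]2OC(=O)[C@H](O)[C@H]2c2ccc(OCOC)cc2)cc1 | intermediate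
12 | (R)-3-hydroxy-5-[4-(methoxymethoxy)benzyl]-4-[4-(methoxymethoxy)phenyl]furan-2(5H)-one | COCOc1ccc(C[C@H]2OC(=O)C(O)=C2c2ccc(OCOC)cc2)cc1 | intermediate (not isolated)
13 | (R)-5-[4-(methoxymethoxy)benzyl]-4-[4-(methoxymethoxy)phenyl]-2-oxo-2,5-dihydrofuran-3-yl acetate | COCOc1ccc(C[C@H]2OC(=O)C(OC(C)=O)=C2c2ccc(OCOC)cc2)cc1 | intermediate
14 | (R)-5-[3-bromo-4-(methoxymethoxy)benzyl]-4-[4-(methoxymethoxy)phenyl]-2-oxo-2,5-dihydrofuran-3-yl acetate | COCOc1ccc(C[C@H]2OC(=O)C(OC(C)=O)=C2c2ccc(OCOC)cc2)cc1Br | intermediate
15 | tributyl(3-methylbut-2-en-1-yl)stannane | CCCC[Sn](CCCC)(CCCC)CC=C(C)C | starting material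
16 | (R)-5-[4-(methoxymethoxy)-3-(3-methylbut-2-en-1-yl)benzyl]-4-[4-(methoxymethoxy)phenyl]-2-oxo-2,5-dihydrofuran-3-yl acetate | COCOc1ccc(C[C@H]2OC(=O)C(OC(C)=O)=C2c2ccc(OCOC)cc2)cc1CC=C(C)C | intermediate
17 | (R)-3-hydroxy-5-[4-hydroxy-3-(3-methylbut-2-en-1-yl)benzyl]-4-(4-hydroxyphenyl)furan-2(5H)-one | CC(C)=CCc1cc(C[C@H]2OC(=O)C(O)=C2c2ccc(O)cc2)ccc1O | target

## Step count and least certain steps

Total: 11 steps. Longest linear sequence: 11 steps (1 to 17 through 2, 5, 6, 8, 9, 10, 11, 13, 14 and 16).

**Step 6 (key step).** The discrimination between the two enantiotopic arms may be insufficient or of the opposite sense, since aryl-bearing arms have not been used in this substrate class. The carbene may also be diverted into cycloaddition to the electron-rich arenes or into dimerisation, and incomplete separation of the diastereomers would erode C5 when C4 is flattened. The fallback sets out from racemic epoxide 5 and returns to the route at enol acetate 13. Hydrolytic kinetic resolution of 5 with the enantiomer of (salen)Co(OAc) (trivalent cobalt; salen = N,N'-bis(3,5-di-tert-butylsalicylidene)cyclohexane-1,2-diamine dianion) that consumes the S epoxide would leave (R)-2-[4-(methoxymethoxy)benzyl]oxirane F1. Opening of F1 with the dianion of (phenylselanyl)acetic acid (LiN(i-Pr)2, THF) and acid-induced lactonisation would give (5R)-5-[4-(methoxymethoxy)benzyl]-3-(phenylselanyl)dihydrofuran-2(3H)-one F2. Selenoxide elimination with H2O2 would give (R)-5-[4-(methoxymethoxy)benzyl]furan-2(5H)-one F3. Conjugate addition of the cuprate made from Grignard reagent 2 and CuBr·SMe2 with Me3SiCl at −78 °C, anti to the benzyl group, would give the trans lactone (4R,5R)-5-[4-(methoxymethoxy)benzyl]-4-[4-(methoxymethoxy)phenyl]dihydrofuran-2(3H)-one F4. Hydroxylation as in step 7 would give (3S,4S,5R)-3-hydroxy-5-[4-(methoxymethoxy)benzyl]-4-[4-(methoxymethoxy)phenyl]dihydrofuran-2(3H)-one F5, which enters step 8 and gives 13.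

**Step 9.** The bromination may discriminate poorly between rings A and B, may attack the enol acetate, or adventitious acid may strip a methoxymethyl group. The fallback sets out from 13 and returns at target 17. The two methoxymethyl groups would be removed first with ZnBr2 and propane-1-thiol in CH2Cl2, which spares the enol acetate, to give (R)-5-(4-hydroxybenzyl)-4-(4-hydroxyphenyl)-2-oxo-2,5-dihydrofuran-3-yl acetate F6. Bromination of the free phenols with NBS in MeCN at low temperature, where the gap between a para-alkylphenol and an acceptor-conjugated phenol is wider than for the ethers, would give (R)-5-(3-bromo-4-hydroxybenzyl)-4-(4-hydroxyphenyl)-2-oxo-2,5-dihydrofuran-3-yl acetate F7. Stille coupling with 15 as in step 10 would give (R)-5-[4-hydroxy-3-(3-methylbut-2-en-1-yl)benzyl]-4-(4-hydroxyphenyl)-2-oxo-2,5-dihydrofuran-3-yl acetate F8, and K2CO3 (catalytic) in MeOH at 0 °C would remove the acetate to give 17.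

**Step 10.** Allylic transposition during transmetalation may give the branched (reverse-prenyl) isomer, or slow oxidative addition into the electron-rich ortho-alkoxy aryl bromide may let protodestannylation win. The fallback sets out from 14 and returns at 16. Stille coupling with allyltributylstannane, which has no allylic ambiguity, would give (R)-5-[3-allyl-4-(methoxymethoxy)benzyl]-4-[4-(methoxymethoxy)phenyl]-2-oxo-2,5-dihydrofuran-3-yl acetate F9. Cross-metathesis of F9 with 2-methylbut-2-ene under the second-generation Grubbs catalyst, (H2IMes)(PCy3)Cl2Ru=CHPh, would give 16.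

**Step 11.** Acid may cyclise the freed ring B phenol onto the prenyl alkene or add HCl or methanol across it before both acetals are gone. The fallback sets out from 14 and returns at 17, with the acid step placed before the prenyl group exists. Methanolic HCl on 14 would give (R)-5-(3-bromo-4-hydroxybenzyl)-3-hydroxy-4-(4-hydroxyphenyl)furan-2(5H)-one F10. Peracetylation with Ac2O and pyridine would give (R)-5-(4-acetoxy-3-bromobenzyl)-4-(4-acetoxyphenyl)-2-oxo-2,5-dihydrofuran-3-yl acetate F11. Stille coupling with 15 would give (R)-5-[4-acetoxy-3-(3-methylbut-2-en-1-yl)benzyl]-4-(4-acetoxyphenyl)-2-oxo-2,5-dihydrofuran-3-yl acetate F12, and K2CO3 (catalytic) in MeOH at 0 °C would give 17.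

## Further compounds

F1 | step 6 | (R)-2-[4-(methoxymethoxy)benzyl]oxirane | COCOc1ccc(C[C@@H]2CO2)cc1
F2 | step 6 | (5R)-5-[4-(methoxymethoxy)benzyl]-3-(phenylselanyl)dihydrofuran-2(3H)-one | COCOc1ccc(C[C@H]2OC(=O)C([Se]c3ccccc3)C2)cc1
F3 | step 6 | (R)-5-[4-(methoxymethoxy)benzyl]furan-2(5H)-one | COCOc1ccc(C[C@H]2OC(=O)C=C2)cc1
F4 | step 6 | (4R,5R)-5-[4-(methoxymethoxy)benzyl]-4-[4-(methoxymethoxy)phenyl]dihydrofuran-2(3H)-one | COCOc1ccc(C[C@H]2OC(=O)C[C@@H]2c2ccc(OCOC)cc2)cc1
F5 | step 6 | (3S,4S,5R)-3-hydroxy-5-[4-(methoxymethoxy)benzyl]-4-[4-(methoxymethoxy)phenyl]dihydrofuran-2(3H)-one | COCOc1ccc(C[C@H]2OC(=O)[C@@H](O)[C@@H]2c2ccc(OCOC)cc2)cc1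
F6 | step 9 | (R)-5-(4-hydroxybenzyl)-4-(4-hydroxyphenyl)-2-oxo-2,5-dihydrofuran-3-yl acetate | Oc1ccc(C[C@H]2OC(=O)C(OC(C)=O)=C2c2ccc(O)cc2)cc1
F7 | step 9 | (R)-5-(3-bromo-4-hydroxybenzyl)-4-(4-hydroxyphenyl)-2-oxo-2,5-dihydrofuran-3-yl acetate | Oc1ccc(C[C@H]2OC(=O)C(OC(C)=O)=C2c2ccc(O)cc2)cc1Br
F8 | step 9 | (R)-5-[4-hydroxy-3-(3-methylbut-2-en-1-yl)benzyl]-4-(4-hydroxyphenyl)-2-oxo-2,5-dihydrofuran-3-yl acetate | CC(C)=CCc1cc(C[C@H]2OC(=O)C(OC(C)=O)=C2c2ccc(O)cc2)ccc1O
F9 | step 10 | (R)-5-[3-allyl-4-(methoxymethoxy)benzyl]-4-[4-(methoxymethoxy)phenyl]-2-oxo-2,5-dihydrofuran-3-yl acetate | COCOc1ccc(C[C@H]2OC(=O)C(OC(C)=O)=C2c2ccc(OCOC)cc2)cc1CC=C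
F10 | step 11 | (R)-5-(3-bromo-4-hydroxybenzyl)-3-hydroxy-4-(4-hydroxyphenyl)furan-2(5H)-one | Oc1ccc(C[C@H]2OC(=O)C(O)=C2c2ccc(O)cc2)cc1Br
F11 | step 11 | (R)-5-(4-acetoxy-3-bromobenzyl)-4-(4-acetoxyphenyl)-2-oxo-2,5-dihydrofuran-3-yl acetate | CC(=O)Oc1ccc(C[C@H]2OC(=O)C(OC(C)=O)=C2c2ccc(OC(C)=O)cc2)cc1Br
F12 | step 11 | (R)-5-[4-acetoxy-3-(3-methylbut-2-en-1-yl)benzyl]-4-(4-acetoxyphenyl)-2-oxo-2,5-dihydrofuran-3-yl acetate | CC(=O)Oc1ccc(C[C@H]2OC(=O)C(OC(C)=O)=C2c2ccc(OC(C)=O)cc2)cc1CC=C(C)C
A1 | alternative 1 | (R)-5-[3-bromo-4-(methoxymethoxy)benzyl]-3-hydroxy-4-[4-(methoxymethoxy)phenyl]furan-2(5H)-one | COCOc1ccc(C[C@H]2OC(=O)C(O)=C2c2ccc(OCOC)cc2)cc1Br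
A2 | alternative 1 | (2R,3R)-2-[3-bromo-4-(methoxymethoxy)benzyl]-3-[4-(methoxymethoxy)phenyl]oxirane | COCOc1ccc(C[C@H]2O[C@@H]2c2ccc(OCOC)cc2)cc1Br
A3 | alternative 2 | (R)-5-[4-(tert-butyldimethylsilyloxy)-3-(3-methylbut-2-en-1-yl)benzyl]-4-[4-(tert-butyldimethylsilyloxy)phenyl]-3-[(4-methoxybenzyl)oxy]furan-2(5H)-one | CC(C)=CCc1cc(C[C@H]2OC(=O)C(OCc3ccc(OC)cc3)=C2c2ccc(O[Si](C)(C)C(C)(C)C)cc2)ccc1O[Si](C)(C)C(C)(C)C
A4 | alternative 2 | (R)-1-[4-(tert-butyldimethylsilyloxy)-3-(3-methylbut-2-en-1-yl)phenyl]-4-[(4-methoxybenzyl)oxy]but-3-yn-2-ol | CC(C)=CCc1cc(C[C@@H](O)C#COCc2ccc(OC)cc2)ccc1O[Si](C)(C)C(C)(C)C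
A5 | alternative 2 | 4-(tert-butyldimethylsilyloxy)phenylmagnesium bromide | CC(C)(C)[Si](C)(C)Oc1ccc([Mg]Br)cc1
A6 | alternative 3 | (S)-5-[4-(methoxymethoxy)-3-(3-methylbut-2-en-1-yl)benzyl]dihydrofuran-2(3H)-one (C5 arranged as in the target) | CC(C)=CCc1cc(C[C@H]2OC(=O)CC2)ccc1OCOC
A7 | alternative 3 | (±)-2-[4-(methoxymethoxy)-3-(3-methylbut-2-en-1-yl)benzyl]cyclobutan-1-one | CC(C)=CCc1cc(CC2CCC2=O)ccc1OCOC
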